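**Assumption:** natural genipin, (1R,4aS,7aS), is taken as the inexpensive commercial chiral starting material. Iridoid numbering is used: C1 acetal, C3=C4(CO2Me), C5/C9 ring fusion, C6–C8 cyclopentene, C10 on C8, C11/C12 lactone α-C/C=O, C13 benzylidene CH. "β" is the face carrying H-5 and H-9.

## Retrosynthetic overview

1. Prismatomerin ⇒ C11=C13 by decarboxylative Knoevenagel of α-carboxy spirolactone 5 with 4-hydroxybenzaldehyde.
2. 5 ⇒ C8–O spirolactone bond by singlet-oxygen ene reaction of C7=C8 (alkene moves to C6=C7), then acyl transfer from a pendant Meldrum's acid in 4.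
3. 4 ⇒ C10–C11 bond and C1–O–C10 tetrahydrofuran by Knoevenagel / oxa-Michael of 10-oxogenipin 2 with Meldrum's acid.
4. 2 ⇒ genipin 1, which supplies C5, C9 and the cyclopenta[c]pyran.
5. Ring order: pyran + cyclopentene (bought) → tetrahydrofuran → spiro-γ-lactone → arylidene. No protecting groups.

## Route

**Step 1**
Reactants: 1, genipin
Product: 2, 10-oxogenipin (C10 CH2OH → CHO; C1 lactol free)
Conditions: activated MnO2 (15 equiv), CH2Cl2, rt
Reagents that add atoms: none
Why: MnO2 allylic oxidation takes only the primary allylic alcohol and leaves the lactol, enol ether and ester alone; no stereocentre is touched (C1 anomerises freely).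

**Step 2**
Reactants: 2, 10-oxogenipin; 3, Meldrum's acid
Product: 4, tricyclic acetal: O on C1 now bonded to C10 (new THF ring C1–O–C10–C8–C9), C7=C8 retained, C10 bears H (α) and a 2,2-dimethyl-4,6-dioxo-1,3-dioxan-5-yl group (β, cis to H-1 and H-9); (1R,5S,9S,10S)
Conditions: Meldrum's acid (1.05 equiv), pyridine, MeCN, 4 Å MS, 0 °C → rt; then Et3N (1.1 equiv), rt; aq. citric acid work-up
Reagents that add atoms: Meldrum's acid (3), CC1(C)OC(=O)CC(=O)O1 (water lost)
Why: Knoevenagel condensation at the enal, then 5-exo-trig oxa-Michael addition of the anomerised C1–OH to the alkylidene Meldrum's acid; the addition is reversible under Et3N, so the bulky group at C10 settles on the convex β face (10S), and C1 is locked R by the cis ring fusion dictated by C9.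

**Step 3**
Reactants: 4; O2
Product: 5, tetracyclic α-carboxy spirolactone: C8 now sp3 with the lactone O on the β face, C6=C7 alkene, γ-lactone O–C8–C10–C11–C12(=O), C11 bearing CO2H (C11 epimers, inconsequential); (1R,5S,8S,9S,10S)
Conditions: O2, TPP (0.5 mol %), CH2Cl2, −20 °C, visible LED; then PPh3 (1.05 equiv), −20 °C → rt; then 40 °C (−acetone)
Reagents that add atoms: dioxygen, O=O (one O retained)
Why: Proposed new method: photo-oxygenative spirolactonisation, in which singlet oxygen attacks C7=C8 from the convex β face in a Schenck ene reaction; only H-6β can be abstracted there (H-10 is on the α face, and loss of H-9 would need a pyramidalised C8=C9 alkene at the junction of three rings), giving the 8β-hydroperoxide with C6=C7; PPh3 cleaves the O–O bond and the tertiary 8β-OH, cis to the C10 side chain, opens the Meldrum's acid ring with loss of acetone to the cis-fused lactone, so C8 (S) is substrate-controlled; the closest known reaction types are the Schenck ene reaction of trisubstituted cyclopentenes and alcoholysis of 5-alkyl Meldrum's acids to malonic half-esters, but this ene/acyl-transfer cascade on such a substrate is untested.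

**Step 4**
Reactants: 5; 6, 4-hydroxybenzaldehyde
Product: 7, prismatomerin
Conditions: 4-HOC6H4CHO (1.5 equiv), piperidine (0.2 equiv), pyridine, 60 °C
Reagents that add atoms: 4-hydroxybenzaldehyde (6), O=Cc1ccc(O)cc1 (CO2 and H2O lost)
Why: Knoevenagel–Doebner decarboxylative condensation of the malonic half-ester-type acid via the piperidinium iminium; anti loss of CO2 and reversible amine addition give the conjugated E-alkene (aryl anti to the lactone C=O), the free phenol is tolerated, and any transient retro-oxa-Michael opening at C10 can re-close only cis, so no stereocentre is lost.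

## Compound list

1 | genipin, methyl (1R,4aS,7aS)-1-hydroxy-7-(hydroxymethyl)-1,4a,5,7a-tetrahydrocyclopenta[c]pyran-4-carboxylate | COC(=O)C1=CO[C@H]([C@H]2[C@@H]1CC=C2CO)O | starting material

2 | 10-oxogenipin, methyl (1R,4aS,7aS)-7-formyl-1-hydroxy-1,4a,5,7a-tetrahydrocyclopenta[c]pyran-4-carboxylate | COC(=O)C1=CO[C@H]([C@H]2[C@@H]1CC=C2C=O)O | intermediate

3 | Meldrum's acid, 2,2-dimethyl-1,3-dioxane-4,6-dione | CC1(C)OC(=O)CC(=O)O1 | starting material

4 | (1R,5S,9S,10S)-1,10-anhydro-10-(2,2-dimethyl-4,6-dioxo-1,3-dioxan-5-yl)genipin | COC(=O)C1=CO[C@@H]2O[C@@H](C3C(=O)OC(C)(C)OC3=O)C4=CC[C@H]1[C@H]24 | intermediate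

5 | (1R,5S,8S,9S,10S)-11-carboxy spirolactone (prismatomerin lacking the benzylidene, CO2H on C11) | COC(=O)C1=CO[C@@H]2O[C@H]3C(C(=O)O)C(=O)O[C@]34C=C[C@H]1[C@H]24 | intermediate

6 | 4-hydroxybenzaldehyde | O=Cc1ccc(O)cc1 | starting material

7 | prismatomerin, (1R,5S,8S,9S,10S), 11(13)E | COC(=O)C1=CO[C@@H]2O[C@H]3/C(=C\c4ccc(O)cc4)C(=O)O[C@]34C=C[C@H]1[C@H]24 | target

## Summary

Total steps: 4. Longest linear sequence: 4 (from genipin).

Three steps most likely to fail:

- **Step 3 (proposed new step).** Risks: the ene reaction may go to C7 or the α face, and the acidic Meldrum's C–H may interfere. Fallback (known chemistry): heat 4 in wet pyridine to the C10-acetic acid (hydrolysis/decarboxylation), then tether-enforced phenylselenolactonisation (PhSeCl; carboxylate can only reach C8 on the β face) and selenoxide syn-elimination (H2O2) towards C6. The arylidene is then installed by LiHMDS aldol with 4-(TBSO)benzaldehyde, MsCl/DBU elimination and TBAF.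
- **Step 2.** Risks: lactol opening, bis-addition, or poor C10 equilibration. Fallback: build the ring before the C–C bond. Acetylate the bridged 1,10-lactol form of 2 and add the silyl ketene acetal of allyl acetate to the C10 oxocarbenium (BF3·OEt2, convex-face attack), then Pd(0) deallylation to the C10-acetic acid and the selenium/aldol endgame above.
- **Step 4.** Risks: simple protodecarboxylation or E/Z mixtures. Fallback: decarboxylate 5 thermally to the parent spirolactone, then lithium enolate aldol with 4-(TBSO)benzaldehyde, mesylation/DBU E1cB elimination to the E-arylidene, and TBAF/AcOH desilylation.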